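The earlier runs and the new flask stem from a simulated flask for substances that don't exist; the scatter is artificial.

The flask is read at 5.0 min, and what stands in it then has to be reckoned from its charges and three earlier runs.

| flask | substrate | coupling partner | remark | time |
|---|---|---|---|---|
| epsilon | 0.50 mM | 0.66 mM | run made earlier |  |
| delta | 0.50 mM | 1 mM | run made earlier |  |
| eta | 0.25 mM | 0.475 mM | run made earlier |  |
| flask | 0.50 mM | 0.475 mM |  | 5.0 min |

| run | time / min | substrate / % | first product / % |
|---|---|---|---|
| epsilon | 0.500 | 23.6 | 68.9 |
| epsilon | 1.00 | 11.7 | 79.1 |
| epsilon | 1.50 | 7.4 | 82.4 |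
| epsilon | 2.50 | 3.4 | 84.6 |
| epsilon | 3.00 | 3.5 | 84.7 |
| epsilon | 4.00 | 2.0 | 85.3 |
| delta | 0.333 | 17.4 | 71.2 |
| delta | 0.500 | 9.5 | 76.8 |
| delta | 0.667 | 5.9 | 79.9 |
| delta | 1.00 | 2.4 | 81.3 |
| delta | 1.50 | 0.6 | 80.4 |
| delta | 2.50 | 0 | 77.7 |
| delta | 4.00 | 0 | 73.5 |
| eta | 0.333 | 37.3 | 56.2 |
| eta | 0.667 | 19.0 | 70.7 |
| eta | 1.00 | 11.9 | 76.7 |
| eta | 2.00 | 3.1 | 79.0 |
| eta | 4.00 | 0.5 | 74.4 |

(scatter of a reading: 0.3 percentage points)

* the substrate standing at 5.0 min, as a percentage of the substrate charged
* the first product standing at 5.0 min, as a percentage of the substrate charged
* the double product standing at 5.0 min, as a percentage of the substrate charged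

- a reading or a percentage of first product counts all its forms, free or not

The flask holds c(coupling partner) 0.475 mM against c(substrate) 0.50 mM, so the coupling partner is the limiting reagent. The shortfall of partner as a share of the substrate charged, the partner gap 5.00 %, looks like the substrate left at the end. Yet the eta run, on the same partner charge, points to more than that. At 0.333 min its readings leave 10.4 % of the converted substrate unaccounted for, and this is read as double product, which carries a second partner.

So, if partner goes nowhere else, substrate left equals the gap plus double product. The reckoning assumes that the flask's partner is consumed at the reading; the eta run, with partner in excess, had substrate down to 3.1 % by 2.00 min, earlier than the flask's reading. Freezing that share gives substrate 13.9 %, double product 8.92 % and first product 77.2 %.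

The forecast, noting that “the partner is limiting”, gives substrate 13 %, first product 80.5 % and double product 6.5 %, with less double product than this reckoning.

The flask gives substrate 15.7 %, first product 77.7 % and double product 6.51 %. Homo dimer stands at 0.00958 mM at 5.00 min, and each one holds two partners. The gap plus double product comes to 11.5 %, which is 4.2 percentage points short of the substrate found. Partner held in homo dimer equals 3.83 % of the substrate charged, and partner still standing equals 0.401 %.

    2 coupling partner → homo dimer (k = 4.30 M⁻¹ s⁻¹)
    coupling partner + first product → double product + by-product (k = 240 M⁻¹ s⁻¹)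
    crystals ⇌ first product, rate k3*(cs3 - [first product]) while solid is left; crystals form when [first product] > cs3 (solubility = 0.00560 mM, k = 1.40 s⁻¹)
    substrate + coupling partner → first product + by-product (k = 140 M⁻¹ s⁻¹)

With 2.0 mM of substrate on the same partner charge, the gap is 76.2 %. That neighbour flask computes to 77.3 % substrate and 0.845 % double product.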